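The route rests on cutting the bond between C2 of the oxolane ring and its 3,4-dimethoxyphenyl group. C2 is bonded to the ring oxygen O1, so it can be an oxocarbenium carbon: the key step ionises a 2-benzenesulfonyl oxolane that already carries the C3/C4 trans-dimethyl pair and the C5 aryl group, and a (3,4-dimethoxyphenyl)zinc reagent adds to O1=C2 from the face opposite the C4 methyl and C5 aryl groups. One operation thus joins the two fragments and sets C2 in the 2,3-cis sense. The precursor comes from O-benzylvanillin by syn-crotylboration and a hydroxyl-directed branched hydroformylation; the threo aryloxypropanol arm is attached afterwards.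

Key step: step 4

Remark: lactol 5 and sulfone 6 are expected as mixtures of C2 epimers. Both converge on the same oxocarbenium ion, so C2 is left undefined in their SMILES. Compounds 1, 2, 7 (THF solution) and 12 are taken as commercial.

Step 1
Reactants: 1 4-(benzyloxy)-3-methoxybenzaldehyde (O-benzylvanillin); 2 (Z)-crotylboronic acid pinacol ester
Product: 3 (1S,2R)-1-[4-(benzyloxy)-3-methoxyphenyl]-2-methylbut-3-en-1-ol
Conditions: (S)-TRIP (5 mol%), 4 Å MS, toluene, −30 °C; aq. NaHCO3 work-up
Reagents that add atoms: none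
Why: Chiral phosphoric acid-catalysed crotylboration through a closed six-membered chair transition state, in which the (Z)-crotyl geometry is translated into the syn (1,2) relationship, while (S)-TRIP, hydrogen-bonded to the boronate oxygen and the formyl hydrogen, should expose the aldehyde face that leads to the (1S) carbinol, the opposite of the (R) sense expected from (R)-TRIP with aryl aldehydes.

Step 2
Reactants: 3 (1S,2R)-1-[4-(benzyloxy)-3-methoxyphenyl]-2-methylbut-3-en-1-ol
Product: 5 (3R,4R,5S)-5-[4-(benzyloxy)-3-methoxyphenyl]-3,4-dimethyloxolan-2-ol, via open-chain hydroxy aldehyde 4 (not isolated)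
Conditions: Rh(acac)(CO)2 (2 mol%), Ph2POMe (10 mol%), CO/H2 (1:1, 20 bar), 4 Å MS, THF, 40 °C
Reagents that add atoms: carbon monoxide, [C-]#[O+]
Why: Hydroxyl-directed branched-selective hydroformylation with a reversibly bound phosphinite directing group, in which transesterification of Ph2POMe with the homoallylic hydroxyl tethers rhodium so that hydrometalation through a six-membered rhodacycle places the formyl group on the internal alkene carbon and turns the terminal CH2 into the C3 methyl, the allylic methyl stereocentre should direct the new centre anti (3,4-trans, also the favoured arrangement at this epimerisable α-carbon), and the γ-hydroxy aldehyde closes spontaneously to the lactol.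

Step 3
Reactants: 5 (3R,4R,5S)-5-[4-(benzyloxy)-3-methoxyphenyl]-3,4-dimethyloxolan-2-ol
Product: 6 (3R,4R,5S)-2-(benzenesulfonyl)-5-[4-(benzyloxy)-3-methoxyphenyl]-3,4-dimethyloxolane
Conditions: PhSO2H, CaCl2, CH2Cl2, rt
Reagents that add atoms: benzenesulfinic acid, OS(=O)c1ccccc1
Why: Acid-mediated anomeric substitution (S-alkylation of the sulfinate by the oxocarbenium ion of the lactol, driven by removal of water with CaCl2) gives the stable 2-sulfonyl cyclic ether, whose C2 configuration does not matter because it is lost on ionisation in step 4.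

Step 4
Reactants: 6 (3R,4R,5S)-2-(benzenesulfonyl)-5-[4-(benzyloxy)-3-methoxyphenyl]-3,4-dimethyloxolane; 7 (3,4-dimethoxyphenyl)magnesium bromide
Product: 10 (2S,3R,4R,5S)-2-[4-(benzyloxy)-3-methoxyphenyl]-5-(3,4-dimethoxyphenyl)-3,4-dimethyloxolane, via arylzinc bromide 8 (not isolated), via cyclic oxocarbenium ion 9 (not isolated)
Conditions: 7, ZnBr2, THF, 0 °C → rt; then 6, THF, rt; aq. NH4Cl
Reagents that add atoms: none
Why: Transmetalation of 7 with ZnBr2 gives arylzinc 8, and zinc(II) as a mild Lewis acid ionises the anomeric C2–S bond of 6 to the cyclic oxocarbenium ion 9 (O1=C2), to which the aryl group is transferred from zinc (arylation of a 2-sulfonyl cyclic ether by an organozinc reagent, a C-glycosylation-type SN1 substitution). No ring is closed; the preformed oxolane only changes C2 from sp2 to sp3. The new stereocentre C2 is controlled by the ring: in the envelope of 9 with the C3 and C4 methyl groups pseudo-equatorial, inside attack brings the aryl group in on the face opposite the C4 methyl and the C5 aryl group, which gives the (S) centre with aryl cis to the C3 methyl and trans to the C4 methyl (2,3-cis-3,4-trans-4,5-cis). The step needs kinetic facial selectivity, because the 2,3-cis product is the less stable epimer; the non-basic arylzinc and the weak Lewis acid should neither eliminate sulfinic acid to the dihydrofuran nor reopen the two benzylic C–O bonds, so no equilibration to the 2,3-trans series is expected. The benzyl and methyl ethers are inert to the reagent.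

Step 5
Reactants: 10 (2S,3R,4R,5S)-2-[4-(benzyloxy)-3-methoxyphenyl]-5-(3,4-dimethoxyphenyl)-3,4-dimethyloxolane
Product: 11 4-[(2S,3R,4R,5S)-5-(3,4-dimethoxyphenyl)-3,4-dimethyloxolan-2-yl]-2-methoxyphenol
Conditions: H2 (1 atm), 10% Pd/C, EtOAc, rt
Reagents that add atoms: none
Why: Catalytic hydrogenolysis of the aryl benzyl ether, which under neutral conditions at 1 atm should be much faster than cleavage of the two cyclic benzylic C–O bonds of the oxolane, so that all four stereocentres stay untouched.

Step 6
Reactants: 12 (S)-N,N-dimethyllactamide; 7 (3,4-dimethoxyphenyl)magnesium bromide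
Product: 13 (2S)-1-(3,4-dimethoxyphenyl)-2-hydroxypropan-1-one
Conditions: 7 (2.3 equiv), THF, −20 → 0 °C; aq. NH4Cl
Reagents that add atoms: none
Why: Grignard acylation by a tertiary amide, in which the first equivalent of 7 deprotonates the hydroxyl and the second adds to the amide carbonyl to give a magnesium-chelated hemiaminal that does not collapse before work-up, so that over-addition is avoided and the (S) centre, protected by the adjacent alkoxide, is retained.

Step 7
Reactants: 13 (2S)-1-(3,4-dimethoxyphenyl)-2-hydroxypropan-1-one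
Product: 14 (2S)-1-(3,4-dimethoxyphenyl)-1-oxopropan-2-yl 4-methylbenzenesulfonate
Conditions: TsCl, pyridine, CH2Cl2, 0 °C
Reagents that add atoms: p-toluenesulfonyl chloride, Cc1ccc(cc1)S(=O)(=O)Cl
Why: O-Sulfonylation of the secondary alcohol with retention at the stereocentre (the C–O bond is not broken), giving an α-keto sulfonate activated for SN2 displacement.

Step 8
Reactants: 11 4-[(2S,3R,4R,5S)-5-(3,4-dimethoxyphenyl)-3,4-dimethyloxolan-2-yl]-2-methoxyphenol; 14 (2S)-1-(3,4-dimethoxyphenyl)-1-oxopropan-2-yl 4-methylbenzenesulfonate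
Product: 15 (2R)-1-(3,4-dimethoxyphenyl)-2-{4-[(2S,3R,4R,5S)-5-(3,4-dimethoxyphenyl)-3,4-dimethyloxolan-2-yl]-2-methoxyphenoxy}propan-1-one
Conditions: BEMP, MeCN, rt
Reagents that add atoms: none
Why: Williamson-type SN2 etherification in which the phosphazene base BEMP gives a naked phenoxide that displaces the α-keto tosylate with inversion, (S) to (R), faster than the sulfonate or the product can enolise.

Step 9
Reactants: 15 (2R)-1-(3,4-dimethoxyphenyl)-2-{4-[(2S,3R,4R,5S)-5-(3,4-dimethoxyphenyl)-3,4-dimethyloxolan-2-yl]-2-methoxyphenoxy}propan-1-one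
Product: 16 (1R,2R)-1-(3,4-dimethoxyphenyl)-2-{4-[(2S,3R,4R,5S)-5-(3,4-dimethoxyphenyl)-3,4-dimethyloxolan-2-yl]-2-methoxyphenoxy}propan-1-ol
Conditions: polymer-supported borohydride (Amberlite IRA-400, BH4− form), MeOH, rt
Reagents that add atoms: none
Why: Substrate-controlled hydride reduction under non-chelating conditions (ammonium counter-ion of the resin), in which Felkin–Anh addition anti to the α-aryloxy group should convert the (R)-ketone into the threo (1R,2R) alcohol, while the oxolane and the ethers do not react with borohydride.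

Compound list
1 | 4-(benzyloxy)-3-methoxybenzaldehyde | COc1cc(C=O)ccc1OCc1ccccc1 | starting material
2 | (Z)-crotylboronic acid pinacol ester | C/C=C\CB1OC(C)(C)C(C)(C)O1 | starting material
3 | (1S,2R)-1-[4-(benzyloxy)-3-methoxyphenyl]-2-methylbut-3-en-1-ol | COc1cc([C@@H](O)[C@H](C)C=C)ccc1OCc1ccccc1 | intermediate
4 | (2R,3R,4S)-4-[4-(benzyloxy)-3-methoxyphenyl]-4-hydroxy-2,3-dimethylbutanal | COc1cc([C@@H](O)[C@H](C)[C@@H](C)C=O)ccc1OCc1ccccc1 | intermediate
5 | (3R,4R,5S)-5-[4-(benzyloxy)-3-methoxyphenyl]-3,4-dimethyloxolan-2-ol (C2 epimers) | COc1cc([C@H]2OC(O)[C@H](C)[C@H]2C)ccc1OCc1ccccc1 | intermediate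
6 | (3R,4R,5S)-2-(benzenesulfonyl)-5-[4-(benzyloxy)-3-methoxyphenyl]-3,4-dimethyloxolane (C2 epimers) | COc1cc([C@H]2OC(S(=O)(=O)c3ccccc3)[C@H](C)[C@H]2C)ccc1OCc1ccccc1 | intermediate
7 | (3,4-dimethoxyphenyl)magnesium bromide | COc1ccc([Mg]Br)cc1OC | starting material
8 | (3,4-dimethoxyphenyl)zinc bromide | COc1ccc([Zn]Br)cc1OC | intermediate
9 | (2S,3R,4R)-2-[4-(benzyloxy)-3-methoxyphenyl]-3,4-dimethyl-3,4-dihydro-2H-furan-1-ium (oxocarbenium ion) | COc1cc([C@H]2[O+]=C[C@H](C)[C@H]2C)ccc1OCc1ccccc1 | intermediate
10 | (2S,3R,4R,5S)-2-[4-(benzyloxy)-3-methoxyphenyl]-5-(3,4-dimethoxyphenyl)-3,4-dimethyloxolane | COc1cc([C@H]2O[C@H](c3ccc(OC)c(OC)c3)[C@H](C)[C@H]2C)ccc1OCc1ccccc1 | intermediate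
11 | 4-[(2S,3R,4R,5S)-5-(3,4-dimethoxyphenyl)-3,4-dimethyloxolan-2-yl]-2-methoxyphenol | COc1cc([C@H]2O[C@H](c3ccc(OC)c(OC)c3)[C@H](C)[C@H]2C)ccc1O | intermediate
12 | (S)-N,N-dimethyllactamide | C[C@H](O)C(=O)N(C)C | starting material
13 | (2S)-1-(3,4-dimethoxyphenyl)-2-hydroxypropan-1-one | C[C@H](O)C(=O)c1ccc(OC)c(OC)c1 | intermediate
14 | (2S)-1-(3,4-dimethoxyphenyl)-1-oxopropan-2-yl 4-methylbenzenesulfonate | C[C@H](OS(=O)(=O)c1ccc(C)cc1)C(=O)c1ccc(OC)c(OC)c1 | intermediate
15 | (2R)-1-(3,4-dimethoxyphenyl)-2-{4-[(2S,3R,4R,5S)-5-(3,4-dimethoxyphenyl)-3,4-dimethyloxolan-2-yl]-2-methoxyphenoxy}propan-1-one | COc1ccc(C(=O)[C@@H](C)Oc2ccc([C@H]3O[C@H](c4ccc(OC)c(OC)c4)[C@H](C)[C@H]3C)cc2OC)cc1OC | intermediate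
16 | (1R,2R)-1-(3,4-dimethoxyphenyl)-2-{4-[(2S,3R,4R,5S)-5-(3,4-dimethoxyphenyl)-3,4-dimethyloxolan-2-yl]-2-methoxyphenoxy}propan-1-ol | COc1ccc([C@@H](O)[C@@H](C)Oc2ccc([C@H]3O[C@H](c4ccc(OC)c(OC)c4)[C@H](C)[C@H]3C)cc2OC)cc1OC | target

Total step count: 9
Longest linear sequence: 7 steps (steps 1, 2, 3, 4, 5, 8, 9); steps 6 and 7 form the side-chain branch.

Steps most likely to fail

Step 2. The directing group may not fully override the intrinsic linear preference, which would give a six-membered lactol, and 1,2-induction at the new C3 centre may be weak. The fallback sets out from 3 and builds the same lactol by alkylation chemistry. Hydroboration–oxidation (9-BBN, THF; then NaBO3) should give (1S,2R)-1-[4-(benzyloxy)-3-methoxyphenyl]-2-methylbutane-1,4-diol F1. Oxidative lactonisation (TEMPO cat., PhI(OAc)2, CH2Cl2) should give (4R,5S)-5-[4-(benzyloxy)-3-methoxyphenyl]-4-methyloxolan-2-one F2. Enolate methylation (LiHMDS, THF, −78 °C; MeI), anti to the C4 methyl and the C5 aryl group, should give (3R,4R,5S)-5-[4-(benzyloxy)-3-methoxyphenyl]-3,4-dimethyloxolan-2-one F3. Half-reduction with DIBAL-H (CH2Cl2, −78 °C) comes back to the route at 5.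

Step 4. Ionisation of the sulfone may be slow, sulfinic acid may be eliminated to the 2,3-dihydrofuran, or facial selectivity may erode.

Step 8. The base may enolise the α-keto tosylate, which would scramble the configuration at the aryloxy carbon, or eliminate it to the aryl vinyl ketone. The fallback sets out from 11 and 13 and skips the isolated sulfonate: a Mitsunobu etherification (PPh3, DIAD, toluene, 0 °C) should join the phenol and the (S)-hydroxy ketone with inversion under neutral conditions. It comes back to the route at 15 and makes no new compound (F0).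

Further compounds
F1 | step 2 | (1S,2R)-1-[4-(benzyloxy)-3-methoxyphenyl]-2-methylbutane-1,4-diol | COc1cc([C@@H](O)[C@H](C)CCO)ccc1OCc1ccccc1
F2 | step 2 | (4R,5S)-5-[4-(benzyloxy)-3-methoxyphenyl]-4-methyloxolan-2-one | COc1cc([C@H]2OC(=O)C[C@H]2C)ccc1OCc1ccccc1
F3 | step 2 | (3R,4R,5S)-5-[4-(benzyloxy)-3-methoxyphenyl]-3,4-dimethyloxolan-2-one | COc1cc([C@H]2OC(=O)[C@H](C)[C@H]2C)ccc1OCc1ccccc1
F0 | step 8 | none | none
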